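**Plan**
- Late cuts: the C1–C10 oxirane, the C11=C13 methylene, the O3 and O8 ester C–O bonds, the C12–O6 lactone bond, then the C3 oxygen and the C15 oxidation level.
- Core cut: the C1=C10 and C4=C5 π bonds are traced back to the C1–C4 and C5–C10 σ bonds of a cis,anti,cis-tricyclo[4.4.0.0(2,5)]decanone. Its central cyclobutane (C4–C5, C1–C10) comes from an enone + cyclobutene ester [2+2]; C7–C11 comes from enolate alkylation.
- Feature used: in the ten-membered ring the segment C10=C1–C2–C3–C4=C5 is a 1,5-diene with a trans C1=C10 and a ring-cis C4=C5 bond. This is the pattern a cis-fused cyclohexane-1,4-diyl releases when the bond shared by its two six-membered rings breaks.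
- Forward order: cyclohexenone ring (aldol) → two four-membered rings (photocycloaddition) → C7 side chain on the rigid tricycle → thermal cycloreversion opens the ten-membered ring → lactone ring → oxirane.
- Stereochemistry: C8 from the amine-catalysed desymmetrising aldol. C8 steers the photocycloaddition and, through the diyl chair, both alkene geometries. C7 by convex-face alkylation of the tricycle; C6 by 1,3-anti Evans–Tishchenko reduction from O8; C3 by CBS reduction; the side-chain oxirane by Sharpless epoxidation; the ring oxirane by peripheral peracid attack.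

Key step: step 10

Remark: germacrane numbering is used for all ring compounds (C1–C10 ring, C11–C13 side chain/lactone, C14 on C10, C15 on C4). β is the face of the C8 oxygen (in the tricycles the face of C14 and H-5, opposite the central cyclobutane); in the target O3, C11 and O8 are β and O6 is α.

Assumption: the quinidine-derived primary amine is taken to give the (R)-enone in step 3; if the sense is opposite, its quinine-derived pseudoenantiomer is used.

**Route**

Step 1
Reactants: 1 hepta-1,6-dien-4-ol
Product: 2 tert-butyl(hepta-1,6-dien-4-yloxy)dimethylsilane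
Conditions: TBSCl, imidazole, DMF, rt
Reagents that add atoms: tert-butyldimethylsilyl chloride (TBSCl), CC(C)(C)[Si](C)(C)Cl
Why: Imidazole-promoted silylation of the only hydroxyl gives a bulky, base-stable ether that later steers the photocycloaddition; no stereocentre is formed.

Step 2
Reactants: 2 tert-butyl(hepta-1,6-dien-4-yloxy)dimethylsilane
Product: 3 4-[(tert-butyldimethylsilyl)oxy]heptane-2,6-dione
Conditions: PdCl2 (cat.), CuCl, O2 (1 atm), DMF/H2O, rt
Reagents that add atoms: water, O
Why: Tsuji–Wacker oxidation turns both terminal alkenes into methyl ketones with Markovnikov selectivity, water supplying the carbonyl oxygen while CuCl/O2 returns palladium to the divalent state; the product is achiral.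

Step 3
Reactants: 3 4-[(tert-butyldimethylsilyl)oxy]heptane-2,6-dione
Product: 4 (R)-5-[(tert-butyldimethylsilyl)oxy]-3-methylcyclohex-2-en-1-one
Conditions: 9-amino-9-deoxy-epi-quinidine (cat.), AcOH (cat.), toluene, −15 °C
Reagents that add atoms: none
Why: Enamine-mediated desymmetrising intramolecular aldol condensation of a 4-substituted heptane-2,6-dione: the chiral primary amine selects one of the two enantiotopic acetonyl arms as donor and so sets the silyloxy-bearing centre (the later C8) as R, the weakly acidic medium avoiding β-elimination.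

Step 4
Reactants: 5 methyl cyclobutanecarboxylate
Product: 6 methyl 1-(phenylselanyl)cyclobutane-1-carboxylate
Conditions: LiN(iPr)2, THF, −78 °C; then PhSeBr
Reagents that add atoms: benzeneselenenyl bromide (PhSeBr), Br[Se]c1ccccc1
Why: α-Selenenylation of the ester lithium enolate, which can form only at the single α-CH.

Step 5
Reactants: 6 methyl 1-(phenylselanyl)cyclobutane-1-carboxylate
Product: 8 methyl cyclobut-1-ene-1-carboxylate, via selenoxide 7 (not isolated)
Conditions: 30% H2O2, pyridine, CH2Cl2, 0 °C → rt
Reagents that add atoms: none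
Why: Oxidation to the selenoxide and its syn-elimination (selenoxide elimination) can only engage a ring β-hydrogen and gives the conjugated cyclobutene ester, which is kept cold and used in excess because it polymerises readily.

Step 6
Reactants: 4 (R)-5-[(tert-butyldimethylsilyl)oxy]-3-methylcyclohex-2-en-1-one; 8 methyl cyclobut-1-ene-1-carboxylate
Product: 9 cis,anti,cis photoadduct (1S,4R,5S,8R,10S): central cyclobutane C1–C4–C5–C10, CO2Me on C4, CH3 on C10, C6 ketone, 8β-OTBS anti to the central cyclobutane
Conditions: hν (Pyrex-filtered Hg lamp), 8 (4 equiv), CH2Cl2, −40 °C; then basic Al2O3, rt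
Reagents that add atoms: none
Why: Enone–alkene [2+2] photocycloaddition through the enone triplet: the electron-poor cyclobutene should add head-to-head (ester carbon C4 to the α-carbon C5, C1 to the β-carbon C10) and exo to give the cis,anti,cis skeleton, approaching the enone face opposite the silyloxy group that sits 1,3 to C10, so that C1, C4, C5 and C10 are set relative to C8 (alumina converges any trans-fused adduct through C5).

Step 7
Reactants: 9 cis,anti,cis photoadduct
Product: 10 7β-allyl photoadduct (1S,4R,5S,7R,8R,10S), allyl cis to the 8-silyloxy group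
Conditions: LiN(iPr)2, THF, −78 °C; then allyl bromide, DMPU, −78 → −40 °C
Reagents that add atoms: allyl bromide, C=CCBr
Why: Kinetic enolate alkylation: deprotonation occurs at the C7 methylene (H-5 is a cyclobutane ring-fusion methine, C4 is quaternary), and allyl bromide should add through a chair-like transition state on the convex face of the cis-fused bicyclo[4.2.0]octanone, away from C4 and its ester, which sets C7 (R) with the allyl group cis to the equatorial C8 silyloxy group.

Step 8
Reactants: 10 7β-allyl photoadduct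
Product: 11 7β-(2-oxoethyl) photoadduct (C12 aldehyde)
Conditions: O3, CH2Cl2, −78 °C; then PPh3, −78 °C → rt
Reagents that add atoms: ozone, [O-][O+]=O
Why: Ozonolysis with reductive work-up cleaves the only alkene present, before any ring alkene exists, to the C12 aldehyde.

Step 9
Reactants: 11 7β-(2-oxoethyl) photoadduct
Product: 12 7β-(1,3-dioxolan-2-ylmethyl) photoadduct (1S,4R,5S,7R,8R,10S), the key-step precursor
Conditions: (TMSOCH2)2, TMSOTf (cat.), CH2Cl2, −78 °C
Reagents that add atoms: 1,2-bis(trimethylsilyloxy)ethane, C[Si](C)(C)OCCO[Si](C)(C)C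
Why: Aprotic silyl-triflate-catalysed acetalisation (Noyori conditions) is selective for the aldehyde over the hindered C6 ketone and stores C12 as a dioxolane that survives heat and hydride.

Step 10
Reactants: 12 7β-(1,3-dioxolan-2-ylmethyl) photoadduct
Product: 13 methyl (7R,8R)-8-[(tert-butyldimethylsilyl)oxy]-7-(1,3-dioxolan-2-ylmethyl)-10-methyl-6-oxocyclodeca-1(10),4-diene-4-carboxylate, C1=C10 E, C4=C5 ring-cis (C3 and C6 cis; E by CIP because of the ester)
Conditions: degassed toluene (dilute), base-free silylated sealed tube, 185 °C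
Reagents that add atoms: none
Why: Thermal cycloreversion of a bicyclo[2.2.0]hexane unit: homolysis of the strained central C1–C4 bond gives a cis-fused cyclohexane-1,4-diyl whose C4 radical is stabilised by the ester, and β-scission of the shared C5–C10 bond then releases both four-membered rings as the C1=C10 and C4=C5 π bonds. The closest known reaction is the thermolysis of cyclobutene–cyclohexenone [2+2] photoadducts to cis,trans-cyclodeca-1,5-dienes (a stepwise retro-[2+2]). No ring is closed by bond formation: the ten-membered ring appears by ring expansion, through fragmentation of the bond common to the two six-membered rings of the diyl. No stereocentre is created (C1, C4, C5 and C10 become trigonal, C7 and C8 are carried through); the alkene geometries follow from the chair of the cis-fused diyl, in which C14 is axial and C9 equatorial at C10 (C2 and C9 end up trans) while C6 is axial at C5 (C3 and C6 end up cis). The selectivity needed is this chair over its ring-flipped partner, which would give the 1(10)Z,4-trans isomer; it is secured by the C8 silyloxy group, equatorial in the productive chair and syn-axial to C14 in the other, which should outweigh the axial C7 chain. The trans,cis-diene should resist Cope rearrangement at this temperature, and neutral glass keeps C7, α to the ketone, from epimerising.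

Step 11
Reactants: 13 cyclodecadienone ester
Product: 14 6,15-diol (C6 carbinol as both epimers, C15 primary allylic alcohol), 8β-OTBS, 7β-(1,3-dioxolan-2-ylmethyl)
Conditions: iBu2AlH, CH2Cl2, −78 °C; aq. potassium sodium tartrate work-up
Reagents that add atoms: none
Why: 1,2-Hydride reduction of the conjugated ester to the C15 allylic alcohol; the C6 ketone is reduced as well (its configuration is irrelevant, C6 being re-oxidised in step 13), while acetal and silyl ether are inert at −78 °C.

Step 12
Reactants: 14 6,15-diol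
Product: 16 C15-methyl allylic alcohol (6-hydroxy-4,10-dimethylcyclodeca-1(10)E,4Z-diene, C6 epimers), via allylic mesylate 15 (not isolated)
Conditions: MsCl, Et3N, THF, −40 °C; then LiEt3BH, −40 → 0 °C
Reagents that add atoms: none
Why: Selective sulfonylation of the primary allylic alcohol over the hindered secondary one, followed by SN2 hydride displacement (deoxygenation), turns C15 into the methyl group without allylic transposition.

Step 13
Reactants: 16 C15-methyl allylic alcohol
Product: 17 (7R,8R)-8-[(tert-butyldimethylsilyl)oxy]-7-(1,3-dioxolan-2-ylmethyl)-4,10-dimethylcyclodeca-1(10)E,4Z-dien-6-one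
Conditions: MnO2, CH2Cl2, rt
Reagents that add atoms: none
Why: Chemoselective MnO2 oxidation of the allylic alcohol restores the C6 enone with the ring-cis C4=C5 bond untouched; both carbinol epimers converge.

Step 14
Reactants: 17 C6 enone
Product: 19 3-hydroxy enone (C3 epimers), via trimethylsilyl dienol ether 18 (not isolated)
Conditions: TMSOTf, Et3N, CH2Cl2, 0 °C; then DMDO (1 equiv), acetone, −78 °C; then aq. citric acid, MeOH, 0 °C
Reagents that add atoms: dimethyldioxirane (DMDO), CC1(C)OO1
Why: Vinylogous Rubottom oxidation: soft enolisation under equilibrating conditions should remove a C3 hydrogen (γ, on the carbon cis to the carbonyl; the α′ hydrogen on C7 is a hindered methine) to give the linear dienol silyl ether, DMDO should epoxidise its terminal, most electron-rich C3=C4 bond far faster than the isolated C1=C10 alkene, and collapse of the epoxide returns the enone with a C3 hydroxyl, the ring holding the diene s-cis so that the ring-cis C4=C5 geometry is regenerated (the C3 configuration is immaterial).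

Step 15
Reactants: 19 3-hydroxy enone
Product: 20 (7R,8R)-8-[(tert-butyldimethylsilyl)oxy]-7-(1,3-dioxolan-2-ylmethyl)-4,10-dimethylcyclodeca-1(10)E,4Z-diene-3,6-dione
Conditions: Dess–Martin periodinane, NaHCO3, CH2Cl2, 0 °C → rt
Reagents that add atoms: none
Why: Dess–Martin oxidation of the allylic alcohol converges both C3 epimers to the cis-enedione, which offers C3 as a ketone for a reagent-controlled reduction later.

Step 16
Reactants: 20 enedione silyl ether
Product: 21 (7R,8R)-8-hydroxy-7-(1,3-dioxolan-2-ylmethyl)-4,10-dimethylcyclodeca-1(10)E,4Z-diene-3,6-dione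
Conditions: HF·pyridine, pyridine, THF, 0 °C
Reagents that add atoms: none
Why: Buffered fluoride desilylation frees the C8 hydroxyl; the β-hydroxy ketone is not exposed to base, so neither elimination nor epimerisation at C7 is expected.

Step 17
Reactants: 22 angelic acid
Product: 23 (Z)-2-methylbut-2-en-1-ol
Conditions: LiAlH4, Et2O, 0 °C
Reagents that add atoms: none
Why: Hydride reduction of the acid to the primary allylic alcohol, run cold so that the Z (angelate) geometry is kept.

Step 18
Reactants: 23 (Z)-2-methylbut-2-en-1-ol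
Product: 24 [(2S,3R)-2,3-dimethyloxiran-2-yl]methanol
Conditions: Ti(OiPr)4 (cat.), L-(+)-diisopropyl tartrate, tBuOOH, 4 Å molecular sieves, CH2Cl2, −20 °C
Reagents that add atoms: tert-butyl hydroperoxide, CC(C)(C)OO
Why: Sharpless asymmetric epoxidation: with the L-(+)-tartrate the titanium-bound peroxide delivers oxygen to the alkene face that gives the (2S,3R)-epoxy alcohol, the Z geometry being carried into the cis relation of the C3 methyl and CH2OH.

Step 19
Reactants: 24 [(2S,3R)-2,3-dimethyloxiran-2-yl]methanol
Product: 25 (2R,3R)-2,3-dimethyloxirane-2-carbaldehyde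
Conditions: (COCl)2, DMSO, Et3N, CH2Cl2, −78 °C; used as a dried solution
Reagents that add atoms: none
Why: Swern oxidation gives the aldehyde with only volatile or water-soluble by-products; C2 is quaternary, so nothing can epimerise.

Step 20
Reactants: 21 8-hydroxy enedione; 25 (2R,3R)-2,3-dimethyloxirane-2-carbaldehyde
Product: 26 (6R,7S,8R)-6α-hydroxy-8β-[(2R,3R)-2,3-dimethyloxirane-2-carbonyloxy]-7β-(1,3-dioxolan-2-ylmethyl)-4,10-dimethylcyclodeca-1(10)E,4Z-dien-3-one
Conditions: SmI2 (0.3 equiv), 25 (5 equiv), THF, −10 °C; then 21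
Reagents that add atoms: none
Why: Evans–Tishchenko reduction: the trivalent samarium alkoxide generated from SmI2 and the aldehyde binds the hemiacetal formed between the C8 hydroxyl and 25, and intramolecular hydride transfer through a six-membered chair should reduce the C6 ketone 1,3-anti to O8 (6α-OH) while O8 emerges as the epoxyangelate, so one step sets C6, differentiates O6 from O8 and installs the side-chain ester; the C3 ketone has no hydroxyl within reach.

Step 21
Reactants: 26 6α-hydroxy 8β-epoxyangelate
Product: 27 6α,12-lactol (12-hydroxy-6α,12-epoxide, C12 epimers), 3-ketone, 8β-epoxyangelate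
Conditions: PPTS (cat.), acetone/H2O, 45 °C
Reagents that add atoms: water, O
Why: Acid-catalysed transacetalisation and hydrolysis: the only free hydroxyl (O6) captures the C12 oxocarbenium ion and closes the trans-fused five-membered lactol (5-exo), without ambiguity because O8 is acylated.

Step 22
Reactants: 27 6α,12-lactol
Product: 28 (6R,7R,8R)-3-oxo-8β-[(2R,3R)-2,3-dimethyloxirane-2-carbonyloxy]germacra-1(10)E,4Z-dien-12,6α-olide
Conditions: TEMPO (cat.), PhI(OAc)2, CH2Cl2, rt
Reagents that add atoms: none
Why: Oxoammonium (TEMPO) oxidation of the lactol to the γ-lactone under non-basic conditions that leave the enone, the epoxy ester and the trisubstituted alkene untouched.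

Step 23
Reactants: 28 3-oxo lactone
Product: 29 (3S,6R,7R,8R)-3β-hydroxy-8β-[(2R,3R)-2,3-dimethyloxirane-2-carbonyloxy]germacra-1(10)E,4Z-dien-12,6α-olide
Conditions: (R)-2-methyl-CBS-oxazaborolidine, catecholborane, toluene, −78 °C
Reagents that add atoms: none
Why: Corey–Bakshi–Shibata reduction: catalyst-controlled 1,2-reduction of the C3 enone carbonyl, with the α-branched alkenyl carbon C4 as the large and the C2 methylene as the small substituent, should give the (3S)-alcohol with the (R)-catalyst; lactone and esters are inert to catecholborane.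

Step 24
Reactants: 29 3β-hydroxy lactone
Product: 30 3β-isobutyryloxy-8β-epoxyangeloyloxy-germacra-1(10)E,4Z-dien-12,6α-olide
Conditions: isobutyric anhydride, Et3N, DMAP (cat.), CH2Cl2, 0 °C
Reagents that add atoms: isobutyric anhydride, CC(C)C(=O)OC(=O)C(C)C
Why: DMAP-catalysed acylation of the only free hydroxyl, the allylic C3 alcohol.

Step 25
Reactants: 30 3β-isobutyrate lactone
Product: 31 11-(dimethylaminomethyl) lactone (C11 epimers)
Conditions: LiN(iPr)2 (1.05 equiv), THF, −78 °C; then (Me2N=CH2)I
Reagents that add atoms: Eschenmoser's salt, (Me2N=CH2)I, C=[N+](C)C.[I-]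
Why: Mannich reaction of the lactone lithium enolate: the lactone α-methylene is the most acidic and most accessible C–H (the isobutyrate α-hydrogen is tertiary and several pKa units weaker, the epoxy ester has none), and the enolate is trapped at −78 °C by the iminium salt.

Step 26
Reactants: 31 11-(dimethylaminomethyl) lactone
Product: 33 3β-isobutyryloxy-8β-epoxyangeloyloxy-germacra-1(10)E,4Z,11(13)-trien-12,6α-olide, via ammonium iodide 32 (not isolated)
Conditions: MeI, MeOH, rt; then NaHCO3, EtOAc/H2O, rt
Reagents that add atoms: none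
Why: Quaternisation and base-induced β-elimination of trimethylamine (Hofmann-type, E1cB) gives the exocyclic α-methylene lactone under conditions mild enough for both esters.

Step 27
Reactants: 33 α-methylene lactone
Product: 34 target, (1R,3S,6R,7R,8R,10R)-1,10-epoxy-3-isobutyryloxy-8-[(2R,3R)-2,3-dimethyloxirane-2-carbonyloxy]germacra-4Z,11(13)-dien-12,6-olide
Conditions: mCPBA, NaHCO3, CH2Cl2, 0 °C
Reagents that add atoms: meta-chloroperbenzoic acid (mCPBA), OOC(=O)c1cccc(Cl)c1
Why: Prilezhaev epoxidation: the trisubstituted C1=C10 bond is the only electron-rich alkene (C4=C5 is deactivated by two allylic acyloxy groups, C11=C13 is conjugated), and the peracid should attack the outer face of this E-alkene in the ring conformer that holds C14 on the β-face, giving the trans (1R,10R)-epoxide; buffering protects the acid-labile product.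

**Compound list**
1 | hepta-1,6-dien-4-ol | C=CCC(O)CC=C | starting material
2 | tert-butyl(hepta-1,6-dien-4-yloxy)dimethylsilane | C=CCC(CC=C)O[Si](C)(C)C(C)(C)C | intermediate
3 | 4-[(tert-butyldimethylsilyl)oxy]heptane-2,6-dione | CC(=O)CC(CC(C)=O)O[Si](C)(C)C(C)(C)C | intermediate
4 | (R)-5-[(tert-butyldimethylsilyl)oxy]-3-methylcyclohex-2-en-1-one | CC1=CC(=O)C[C@H](O[Si](C)(C)C(C)(C)C)C1 | intermediate
5 | methyl cyclobutanecarboxylate | COC(=O)C1CCC1 | starting material
6 | methyl 1-(phenylselanyl)cyclobutane-1-carboxylate | COC(=O)C1(CCC1)[Se]c1ccccc1 | intermediate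
7 | methyl 1-(phenylseleninyl)cyclobutane-1-carboxylate (selenoxide, not isolated) | COC(=O)C1(CCC1)[Se](=O)c1ccccc1 | intermediate
8 | methyl cyclobut-1-ene-1-carboxylate | COC(=O)C1=CCC1 | intermediate
9 | cis,anti,cis photoadduct (1S,4R,5S,8R,10S), 8β-OTBS anti to the central cyclobutane | COC(=O)[C@]12CC[C@H]1[C@]3(C)C[C@@H](O[Si](C)(C)C(C)(C)C)CC(=O)[C@H]23 | intermediate
10 | 7β-allyl photoadduct (7R) | COC(=O)[C@]12CC[C@H]1[C@]3(C)C[C@@H](O[Si](C)(C)C(C)(C)C)[C@@H](CC=C)C(=O)[C@H]23 | intermediate
11 | 7β-(2-oxoethyl) photoadduct | COC(=O)[C@]12CC[C@H]1[C@]3(C)C[C@@H](O[Si](C)(C)C(C)(C)C)[C@@H](CC=O)C(=O)[C@H]23 | intermediate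
12 | 7β-(1,3-dioxolan-2-ylmethyl) photoadduct (key-step precursor) | COC(=O)[C@]12CC[C@H]1[C@]3(C)C[C@@H](O[Si](C)(C)C(C)(C)C)[C@@H](CC4OCCO4)C(=O)[C@H]23 | intermediate
13 | methyl (7R,8R)-8-OTBS-7-(1,3-dioxolan-2-ylmethyl)-10-methyl-6-oxocyclodeca-1(10),4-diene-4-carboxylate, 1(10)E, C4=C5 ring-cis (key-step product) | O=C1/C=C(/C(=O)OC)CC/C=C(\C)C[C@@H](O[Si](C)(C)C(C)(C)C)[C@H]1CC2OCCO2 | intermediate
14 | 6,15-diol (C6 epimers) | OC1/C=C(/CO)CC/C=C(\C)C[C@@H](O[Si](C)(C)C(C)(C)C)[C@H]1CC2OCCO2 | intermediate
15 | C15 allylic mesylate (not isolated) | OC1/C=C(/COS(C)(=O)=O)CC/C=C(\C)C[C@@H](O[Si](C)(C)C(C)(C)C)[C@H]1CC2OCCO2 | intermediate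
16 | C15-methyl allylic alcohol (C6 epimers) | OC1/C=C(/C)CC/C=C(\C)C[C@@H](O[Si](C)(C)C(C)(C)C)[C@H]1CC2OCCO2 | intermediate
17 | (7R,8R)-8-OTBS-7-(1,3-dioxolan-2-ylmethyl)-4,10-dimethylcyclodeca-1(10)E,4Z-dien-6-one | O=C1/C=C(/C)CC/C=C(\C)C[C@@H](O[Si](C)(C)C(C)(C)C)[C@H]1CC2OCCO2 | intermediate
18 | 6-(trimethylsilyloxy)-3,5-dienol ether (not isolated; geometry of the two new double bonds not assigned) | C[Si](C)(C)OC1=CC(C)=CC/C=C(\C)C[C@@H](O[Si](C)(C)C(C)(C)C)[C@H]1CC2OCCO2 | intermediate
19 | 3-hydroxy-4Z-en-6-one (C3 epimers) | O=C1/C=C(/C)C(O)C/C=C(\C)C[C@@H](O[Si](C)(C)C(C)(C)C)[C@H]1CC2OCCO2 | intermediate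
20 | (7R,8R)-8-OTBS-7-(1,3-dioxolan-2-ylmethyl)-4,10-dimethylcyclodeca-1(10)E,4Z-diene-3,6-dione | O=C1/C=C(/C)C(=O)C/C=C(\C)C[C@@H](O[Si](C)(C)C(C)(C)C)[C@H]1CC2OCCO2 | intermediate
21 | (7R,8R)-8-hydroxy-7-(1,3-dioxolan-2-ylmethyl)-4,10-dimethylcyclodeca-1(10)E,4Z-diene-3,6-dione | O=C1/C=C(/C)C(=O)C/C=C(\C)C[C@@H](O)[C@H]1CC2OCCO2 | intermediate
22 | angelic acid, (Z)-2-methylbut-2-enoic acid | C/C=C(/C)C(=O)O | starting material
23 | (Z)-2-methylbut-2-en-1-ol | C/C=C(/C)CO | intermediate
24 | [(2S,3R)-2,3-dimethyloxiran-2-yl]methanol | OC[C@]1(C)O[C@@H]1C | intermediate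
25 | (2R,3R)-2,3-dimethyloxirane-2-carbaldehyde | O=C[C@]1(C)O[C@@H]1C | intermediate
26 | (6R,7S,8R)-6α-hydroxy-8β-epoxyangeloyloxy-7β-(1,3-dioxolan-2-ylmethyl)-4,10-dimethylcyclodeca-1(10)E,4Z-dien-3-one | O[C@@H]1/C=C(/C)C(=O)C/C=C(\C)C[C@@H](OC(=O)[C@]2(C)O[C@@H]2C)[C@H]1CC3OCCO3 | intermediate
27 | 6α,12-lactol (C12 epimers), 3-ketone, 8β-epoxyangelate | C1C(O)O[C@@H]2/C=C(/C)C(=O)C/C=C(\C)C[C@@H](OC(=O)[C@]3(C)O[C@@H]3C)[C@@H]12 | intermediate
28 | (6R,7R,8R)-3-oxo-8β-epoxyangeloyloxy-germacra-1(10)E,4Z-dien-12,6α-olide | C1C(=O)O[C@@H]2/C=C(/C)C(=O)C/C=C(\C)C[C@@H](OC(=O)[C@]3(C)O[C@@H]3C)[C@@H]12 | intermediate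
29 | (3S,6R,7R,8R)-3β-hydroxy-8β-epoxyangeloyloxy-germacra-1(10)E,4Z-dien-12,6α-olide | C1C(=O)O[C@@H]2/C=C(/C)[C@@H](O)C/C=C(\C)C[C@@H](OC(=O)[C@]3(C)O[C@@H]3C)[C@@H]12 | intermediate
30 | 3β-isobutyryloxy-8β-epoxyangeloyloxy-germacra-1(10)E,4Z-dien-12,6α-olide | C1C(=O)O[C@@H]2/C=C(/C)[C@@H](OC(=O)C(C)C)C/C=C(\C)C[C@@H](OC(=O)[C@]3(C)O[C@@H]3C)[C@@H]12 | intermediate
31 | 11-(dimethylaminomethyl) lactone (C11 epimers) | CN(C)CC1C(=O)O[C@@H]2/C=C(/C)[C@@H](OC(=O)C(C)C)C/C=C(\C)C[C@@H](OC(=O)[C@]3(C)O[C@@H]3C)[C@@H]12 | intermediate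
32 | 11-(trimethylammoniomethyl) lactone iodide (not isolated) | C[N+](C)(C)CC1C(=O)O[C@@H]2/C=C(/C)[C@@H](OC(=O)C(C)C)C/C=C(\C)C[C@@H](OC(=O)[C@]3(C)O[C@@H]3C)[C@@H]12.[I-] | intermediate
33 | 3β-isobutyryloxy-8β-epoxyangeloyloxy-germacra-1(10)E,4Z,11(13)-trien-12,6α-olide | C=C1C(=O)O[C@@H]2/C=C(/C)[C@@H](OC(=O)C(C)C)C/C=C(\C)C[C@@H](OC(=O)[C@]3(C)O[C@@H]3C)[C@@H]12 | intermediate
34 | CNP0117882.2, (1R,3S,6R,7R,8R,10R)-1,10-epoxy-3-isobutyryloxy-8-[(2R,3R)-2,3-dimethyloxirane-2-carbonyloxy]germacra-4Z,11(13)-dien-12,6-olide | C=C1C(=O)O[C@@H]2/C=C(/C)[C@@H](OC(=O)C(C)C)C[C@H]3O[C@]3(C)C[C@@H](OC(=O)[C@]3(C)O[C@@H]3C)[C@@H]12 | target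

**Count**
Total: 27 steps. Longest linear sequence: 22 steps (steps 1–3, 6–16, 20–27).

**Steps most likely to fail**

Step 10 (key step). What may go wrong: leakage through the ring-flipped chair of the diyl, whose bias is lowered by the axial C7 chain, giving the 1(10)Z,4-trans isomer; loss of the C7 configuration by enolisation at 185 °C; or onward Cope rearrangement. Fallback: reverse the order of side-chain attachment and ring opening. It sets out from 9, which has no axial substituent in the productive chair. Heating 9 under the conditions of step 10 gives methyl (8R)-8-[(tert-butyldimethylsilyl)oxy]-10-methyl-6-oxocyclodeca-1(10),4-diene-4-carboxylate F3. Its kinetic lithium enolate (LiN(iPr)2, THF/HMPA, −78 °C) is then alkylated at C7 with 2-(iodomethyl)-1,3-dioxolane on the ten-membered ring; the C7 epimers are separated or equilibrated through the ketone, and the route is rejoined at 13.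

Step 7. What may go wrong: poor facial selectivity, the vicinal silyloxy group overriding the convex-face bias and sending the allyl group to the face anti to it. Fallback: make the last bond formed at C7 a C–H bond. It sets out from 9. Aldol addition of the lithium enolate to 1,3-dioxolane-2-carbaldehyde gives the β-hydroxy ketone F1. Dehydration (Burgess reagent, toluene, 50 °C) gives the (E)-alkylidene ketone F2. Hydrogenation (H2, Pd/C, EtOAc) then delivers hydrogen to C7 from the face that an electrophile prefers, anti to the silyloxy group, which leaves the side chain cis to it. This gives 12 directly and bypasses 10 and 11.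

Step 20. What may go wrong: slow hemiacetal formation with the hindered epoxy aldehyde, opening of its oxirane by Lewis-acidic trivalent samarium, or acyl migration from O8 to O6. Fallback: separate the reduction from the esterification. It sets out from 21. Evans–Tishchenko reduction with acetaldehyde (SmI2 cat., THF, −10 °C) gives the 6α-hydroxy 8β-acetate F4. Silylation (TESCl, imidazole, DMF) gives the 6-triethylsilyl ether F5, and methanolysis (K2CO3, MeOH, 0 °C) gives the 8β-alcohol F6. Yamaguchi esterification (2,4,6-trichlorobenzoyl chloride, Et3N, DMAP, toluene) with (2R,3R)-2,3-dimethyloxirane-2-carboxylic acid F7, made from 25 by Pinnick oxidation (NaClO2, NaH2PO4, 2-methylbut-2-ene), gives the 8β-epoxyangelate 6-silyl ether F8. HF·pyridine removes the silyl group and the route is rejoined at 26.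

**Further compounds**
F1 | step 7 | 7-[(1,3-dioxolan-2-yl)hydroxymethyl] photoadduct (aldol adduct, epimers) | COC(=O)[C@]12CC[C@H]1[C@]3(C)C[C@@H](O[Si](C)(C)C(C)(C)C)C(C(O)C4OCCO4)C(=O)[C@H]23
F2 | step 7 | 7-[(E)-(1,3-dioxolan-2-yl)methylidene] photoadduct | COC(=O)[C@]12CC[C@H]1[C@]3(C)C[C@@H](O[Si](C)(C)C(C)(C)C)/C(=C\C4OCCO4)C(=O)[C@H]23
F3 | step 10 | methyl (8R)-8-[(tert-butyldimethylsilyl)oxy]-10-methyl-6-oxocyclodeca-1(10),4-diene-4-carboxylate, 1(10)E, C4=C5 ring-cis | O=C1/C=C(/C(=O)OC)CC/C=C(\C)C[C@@H](O[Si](C)(C)C(C)(C)C)C1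
F4 | step 20 | 6α-hydroxy-8β-acetoxy-7β-(1,3-dioxolan-2-ylmethyl)-4,10-dimethylcyclodeca-1(10)E,4Z-dien-3-one | O[C@@H]1/C=C(/C)C(=O)C/C=C(\C)C[C@@H](OC(C)=O)[C@H]1CC2OCCO2
F5 | step 20 | 6α-triethylsilyloxy 8β-acetate | CC[Si](CC)(CC)O[C@@H]1/C=C(/C)C(=O)C/C=C(\C)C[C@@H](OC(C)=O)[C@H]1CC2OCCO2
F6 | step 20 | 6α-triethylsilyloxy 8β-alcohol | CC[Si](CC)(CC)O[C@@H]1/C=C(/C)C(=O)C/C=C(\C)C[C@@H](O)[C@H]1CC2OCCO2
F7 | step 20 | (2R,3R)-2,3-dimethyloxirane-2-carboxylic acid (epoxyangelic acid) | OC(=O)[C@]1(C)O[C@@H]1C
F8 | step 20 | 6α-triethylsilyloxy 8β-epoxyangelate | CC[Si](CC)(CC)O[C@@H]1/C=C(/C)C(=O)C/C=C(\C)C[C@@H](OC(=O)[C@]2(C)O[C@@H]2C)[C@H]1CC3OCCO3
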